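If target fills these flasks long before it drifts to its isomer, the time of reading tells which of the two stands higher.

    substrate + target → 2 target (k1 = 1.0 L mol⁻¹ s⁻¹)
    substrate → target (k2 = 3.7 × 10⁻⁵ s⁻¹)
    target ⇌ isomer of the product (K3 = 50, k3 = 0.0024 s⁻¹)
    substrate + target → side product (k4 = 0.0035 L mol⁻¹ s⁻¹)
    2 substrate → self-condensation product (k5 = 0.0075 L mol⁻¹ s⁻¹)

common to all: substrate 0.51 M; target 5.10 mM
- noon: time 8.0 min
- spring: time 4.0 min

- percentages count the substrate that a species holds: one side product or self-condensation product counts as two
- where a step has two of a species, its rate is k times that concentration squared, and two are used at each turn
- run time (noon): 8.0 min

1. which of the two there is more of at the end, noon (isomer of the product / target)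
2. which of the two there is more of at the end, spring (isomer of the product / target)
3. final target, as a percentage of the substrate charged, in noon
4. final target, as a percentage of the substrate charged, in spring

Noon and spring had the same charge and differed in their time of reading. I reckoned the flask at both ends and joined them.

At the early end, while c(substrate) stood near its charge, c(target) multiplied at 0.510 s⁻¹. At that rate I reckoned 0.150 min from its seed to the size of the charge, and I called this estimate the growth time.

At the late end, c(isomer of the product)/c(target) tended to 50. Target and isomer together, the pool, approached that ratio with a relaxation time of 6.81 min.

I could treat these one after the other because the growth time was far shorter than the relaxation time. Target's share of the pool then fell exponentially from one towards 1.96 %, and the size of the pool cancelled in that share.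

The two species stood equal when the share reached half. That took 0.713 relaxation times after the growth time. This gave the crossing time, the moment when c(isomer of the product) overtakes c(target): 5.01 min.

Noon was read later than that, so I chose isomer of the product. Spring was read earlier, so I chose target. Target's share of the pool came to 32.9 % for noon and 57.7 % for spring. I did not reckon the size of the pool, so my reckoning stopped there.

The forecast took a pool of about 0.485 M. It named isomer of the product for noon and target for spring, with target at 31.3 % and 54.8 %, saying that “the isomer has overtaken the target by 8 min but not by 4 min”.

The simulation gave the forecast's choices, with target at 31.3 % in noon and 54.8 % in spring. Noon, read at 8.0 min, past my reckoned crossing time of 5.01 min, held 63.8 % as isomer of the product against 31.3 % as target, while spring, read at 4.0 min, before it, held 40.2 % as isomer against 54.8 % as target. The same charge read at 3.0 min, earlier still, held 31.8 % as isomer of the product against 63.2 % as target.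

(The constants stand for no real mixture, and the outcome is calculated.)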